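Target readings cannot tell me whether a plateau is a balance or an end.

| setting | amber | violet | flask |
|---|---|---|---|
| substrate | 0.22 M | 0.44 M | 0.22 M |
| partner | 0.396 M | 0.396 M | 0.396 M |
| temperature | 50 °C | 50 °C | 50 °C |
| remark | the very flask that is asked about, followed so far | run made earlier |  |
| time |  |  | 20 h |

| amber: time / h | amber: target / % | violet: time / min | violet: target / % |
|---|---|---|---|
| 1.50 | 18.5 | 5.00 | 0.4 |
| 3.00 | 43.8 | 10.0 | 0.4 |
| 6.00 | 69.6 | 15.0 | 0.6 |
| 10.0 | 80.2 | 20.0 | 0.6 |
| 20.0 | 84.1 | 25.0 | 1.0 |

(scatter of a reading: 0.5 percentage points)

- summer: change nothing and wait 6.0 h more
- midnight: at 20 h raise the temperature by 15 K, then wait 6.0 h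
- noon: at 20 h take out 90% of the target then present, then wait 6.0 h
- dawn: at 20 h add partner, 50.0% of the amount charged, then wait 6.0 h

1. target, in percent of the substrate first charged, at 20 h
2. which option adds most target ("none" when 2 percentage points or less is all one gets) (summer / midnight / noon / dawn / none)
3. target present, with what was taken out counted in, in percent of the substrate first charged, after midnight
4. target present, with what was taken out counted in, in percent of the substrate first charged, after noon

- target taken out counts as made
- the earlier runs do not show what temperature does; that part of a forecast is a guess
- additions bring no volume worth counting

The violet run looks nearly like the amber flask: same partner, same temperature, but twice the substrate. If one partner goes into each target, the violet charge allows target up to 90.0% of the substrate. The amber charge holds 1.80 partner per substrate, more partner than substrate, so there substrate is the limiting reagent and the charge allows 100 percent. So the amount of partner charged does not explain why amber levels at 84.1%, which is less than that. The violet readings end at 1.0% after 25.0 min, sooner than the first amber reading at 1.50 h. They show a slow start and no ending.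

Amber shows that start too. It gains 18.5% by 1.50 h, then more, 25 percentage points, in the next stretch of equal length. So I take it that something unseen builds up before target, and such a thing may go two ways. Then each portion of substrate is shared out once, and the plateau is an end. My measure is the selectivity factor S, target at the plateau divided by what is missing from the charge: 5.29 in the amber flask. A late action can then touch just the material not yet shared. I commit to 84.1% now, to no option worth 2 points, and to the same figure after midnight and noon.

The forecast says 84.2% now, noon as best, 85% after midnight and 92.5% after noon, as the stall “looks more like an equilibrium than a dying reaction”.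

The simulated flask gives 84.2% now, none as best, 84.2% after midnight and 84.2% after noon.

    open intermediate + second intermediate → target (k = 0.0470 L mol⁻¹ min⁻¹, Ea = 56.0 kJ mol⁻¹)
    2 open intermediate → homo product (k = 0.0350 L mol⁻¹ min⁻¹, Ea = 85.0 kJ mol⁻¹)
    partner → second intermediate (k = 0.0210 min⁻¹, Ea = 91.0 kJ mol⁻¹)
    substrate → open intermediate (k = 0.00710 min⁻¹, Ea = 102 kJ mol⁻¹)
    (constants at 50 °C)

Target falls short mainly because open intermediate pairs off into homo product: without that path the run gives 99.9%, not 84.2%. At 20.0 h this flask holds 0.0653% as substrate and open intermediate, so S promises 0.055 points; the options add 0.06 points to 0.065 points. In a neighbour flask like this one but with 0.67 M of partner, c(open intermediate) sinks as c(second intermediate) rises, so I scale S by the square of the partner charge. That gives 15.1, a target share of 93.8%; the neighbour flask computes to 92.5%.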